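**Retrosynthetic overview**
1. C3–CH2CO2H: silyl ketene acetal adds to a C3 peroxycarbenium ion (axial attack, cis to the C4 ethyl).
2. C6–Et (quaternary centre): ethyl transfer from Et2Zn to a C6 peroxycarbenium ion of a 3,6-dioxygenated 1,2-dioxane (new step).
3. 1,2-Dioxane, the only ring formed: Co/O2 oxidative ring expansion of a 1-alkenyl-2-silyloxycyclobutanol (O2 inserted into C1–C2 of the purchased four-membered ring).
4. Cyclobutanol: alkenyllithium (alkyne carboalumination/iodination) plus (2S,3R)-2-silyloxy-3-ethylcyclobutanone (chiral-base desymmetrisation, Rubottom oxidation).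
5. Side-chain stereocentre: Rh/(S)-binap 1,4-addition of butenylboronic acid to methyl pent-2-enoate, then ester to alkyne.

Assumption: 2 and 8 are bought as catalogue building blocks; ketene bis(trimethylsilyl) acetal is a reagent made beforehand from trimethylsilyl acetate, LDA and TMSCl.

Ring positions in 15–22 use the target numbering (O1, O2, C3, C4, C5, C6).

**Step 1**
Reactants: 1 methyl (E)-pent-2-enoate; 2 (E)-but-1-en-1-ylboronic acid
Product: 3 methyl (3R,4E)-3-ethylhept-4-enoate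
Conditions: [Rh(OH)((S)-binap)]2 (1.5 mol %), 2 (2 equiv), dioxane/H2O 10:1, 50 °C
Reagents that add atoms: none
Why: Hayashi–Miyaura Rh-catalysed asymmetric 1,4-addition, in which the (S)-binap–Rh–alkenyl species adds to the 2si/3re face of the (E)-enoate with retention of alkene geometry and sets the stereocentre as R (C10 of the target).

**Step 2**
Reactants: 3 methyl (3R,4E)-3-ethylhept-4-enoate
Product: 5 (4R,5E)-4-ethyloct-5-en-1-yne, via aldehyde 4 (not isolated)
Conditions: DIBAL-H (1.05 equiv), CH2Cl2, −78 °C; then MeOH, K2CO3, dimethyl (1-diazo-2-oxopropyl)phosphonate, −78 °C → rt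
Reagents that add atoms: dimethyl (1-diazo-2-oxopropyl)phosphonate (Ohira–Bestmann reagent), CC(=O)C(=[N+]=[N-])P(=O)(OC)OC
Why: One-pot partial ester reduction and Seyferth–Gilbert (Ohira–Bestmann) homologation; the stereocentre is β to the aldehyde and is not touched.

**Step 3**
Reactants: 5 (4R,5E)-4-ethyloct-5-en-1-yne
Product: 7 (1E,4R,5E)-4-ethyl-1-iodo-2-methylocta-1,5-diene, via alkenylalane 6 (not isolated)
Conditions: Me3Al (2 equiv), Cp2ZrCl2 (0.25 equiv), CH2Cl2, 0 °C → rt; then I2, THF, −30 → 0 °C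
Reagents that add atoms: trimethylaluminium, C[Al](C)C; iodine, II
Why: Negishi Zr-catalysed syn-carboalumination of the terminal alkyne followed by iodinolysis with retention gives the (E)-2-methylalkenyl iodide, and the internal (E)-alkene is inert.

**Step 4**
Reactants: 8 3-ethylcyclobutan-1-one
Product: 10 (R)-triethyl[(3-ethylcyclobut-1-en-1-yl)oxy]silane, via lithium enolate 9 (not isolated)
Conditions: C2-symmetric bis(1-phenylethyl)amine (the enantiomer that delivers (R)-10), n-BuLi, LiCl, THF, −100 °C, TESCl present (internal quench)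
Reagents that add atoms: chlorotriethylsilane, CC[Si](Cl)(CC)CC
Why: Enantioselective deprotonation of the prochiral ketone with a Simpkins-type chiral lithium amide differentiates the two α-CH2 groups and fixes the ring stereocentre as R (C4 of the target); the sense of induction is to be assigned by analogy with 3-substituted cyclobutanones and confirmed in a calibration run.

**Step 5**
Reactants: 10 (R)-triethyl[(3-ethylcyclobut-1-en-1-yl)oxy]silane
Product: 12 (2S,3R)-3-ethyl-2-[(triethylsilyl)oxy]cyclobutan-1-one, via silyloxy epoxide 11 (not isolated)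
Conditions: DMDO (1.1 equiv), acetone/CH2Cl2, −40 → 0 °C
Reagents that add atoms: dimethyldioxirane, CC1(C)OO1
Why: Rubottom oxidation, in which epoxidation anti to the ethyl group and 1,4-silyl shift give the α-silyloxy ketone; DMDO avoids Baeyer–Villiger oxidation of the cyclobutanone, and the C2 configuration is of no consequence later.

**Step 6**
Reactants: 7 (1E,4R,5E)-4-ethyl-1-iodo-2-methylocta-1,5-diene; 12 (2S,3R)-3-ethyl-2-[(triethylsilyl)oxy]cyclobutan-1-one
Product: 14 (1S,2S,3R)-3-ethyl-1-[(1E,4R,5E)-4-ethyl-2-methylocta-1,5-dien-1-yl]-2-[(triethylsilyl)oxy]cyclobutan-1-ol, via alkenyllithium 13 (not isolated)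
Conditions: 7, t-BuLi (2.0 equiv), Et2O, −78 °C; then 12, −78 °C; then AcOH (1.1 equiv), −78 °C
Reagents that add atoms: none
Why: Iodine–lithium exchange with retention of alkene geometry and 1,2-addition to the strained ketone anti to the α-silyloxy group; the cold acidic quench prevents O-to-O silyl migration, and the C1 configuration is lost in the next step.

**Step 7**
Reactants: 14 (1S,2S,3R)-3-ethyl-1-[(1E,4R,5E)-4-ethyl-2-methylocta-1,5-dien-1-yl]-2-[(triethylsilyl)oxy]cyclobutan-1-ol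
Product: 16 (4R)-4-ethyl-6-hydroxy-6-[(1E,4R,5E)-4-ethyl-2-methylocta-1,5-dien-1-yl]-3-[(triethylsilyl)oxy]-1,2-dioxane, via hydroperoxy enone 15 (not isolated)
Conditions: Co(acac)2 (20 mol %), O2 (1 atm), THF, rt → 40 °C
Reagents that add atoms: dioxygen, O=O
Why: Cobalt/O2 oxidative ring expansion of a cyclobutanol, in which the alkoxy radical undergoes β-scission of C1–C2 toward the α-silyloxy radical (not the primary C4 radical), O2 is captured and the hydroperoxide closes onto the enone carbonyl; C3 and C6 form as anomeric mixtures that are erased in steps 9 and 10, and the C4 ethyl centre is not involved.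

**Step 8**
Reactants: 16 (4R)-4-ethyl-6-hydroxy-6-[(1E,4R,5E)-4-ethyl-2-methylocta-1,5-dien-1-yl]-3-[(triethylsilyl)oxy]-1,2-dioxane
Product: 17 (4R)-4-ethyl-6-[(1E,4R,5E)-4-ethyl-2-methylocta-1,5-dien-1-yl]-3-[(triethylsilyl)oxy]-1,2-dioxan-6-yl acetate
Conditions: Ac2O, Et3N, DMAP (cat.), CH2Cl2, 0 °C
Reagents that add atoms: acetic anhydride, CC(=O)OC(C)=O
Why: DMAP-catalysed acylation of the cyclic peroxyhemiketal hydroxyl traps the closed form and installs a leaving group that ionises far more easily than the C3 silyl acetal.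

**Step 9**
Reactants: 17 (4R)-4-ethyl-6-[(1E,4R,5E)-4-ethyl-2-methylocta-1,5-dien-1-yl]-3-[(triethylsilyl)oxy]-1,2-dioxan-6-yl acetate
Product: 19 (4R,6R)-4,6-diethyl-6-[(1E,4R,5E)-4-ethyl-2-methylocta-1,5-dien-1-yl]-3-[(triethylsilyl)oxy]-1,2-dioxane, via peroxycarbenium triflate 18 (not isolated)
Conditions: Et2Zn (3 equiv), TMSOTf (1.1 equiv), CH2Cl2, −78 °C
Reagents that add atoms: diethylzinc, CC[Zn]CC
Why: Proposed new method: TMSOTf ionises the tertiary, alkenyl-stabilised C6 acetate (not the secondary C3 silyl acetal) to peroxycarbenium ion 18, and Et2Zn delivers ethyl along the pseudo-axial trajectory of the half-chair that keeps the C4 ethyl pseudo-equatorial (chair-like transition state), so the new ethyl ends axial and trans to the C4 ethyl (6R) while the alkenyl group becomes equatorial; the closest known reaction types are Lewis-acid-mediated additions of allylsilanes and silyl enol ethers to peroxycarbenium ions and TMSOTf-promoted dialkylzinc additions to cyclic α-acetoxy ethers, and dialkyl peroxides are expected to tolerate Et2Zn at −78 °C.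

**Step 10**
Reactants: 19 (4R,6R)-4,6-diethyl-6-[(1E,4R,5E)-4-ethyl-2-methylocta-1,5-dien-1-yl]-3-[(triethylsilyl)oxy]-1,2-dioxane
Product: 22 2-[(3R,4R,6R)-4,6-diethyl-6-[(1E,4R,5E)-4-ethyl-2-methylocta-1,5-dien-1-yl]-1,2-dioxan-3-yl]acetic acid, via peroxycarbenium triflate 20 (not isolated), via trimethylsilyl ester 21 (not isolated)
Conditions: ketene bis(trimethylsilyl) acetal (3 equiv), TMSOTf (1.0 equiv), CH2Cl2, −78 → −40 °C; then pH 4 aqueous buffer
Reagents that add atoms: ketene bis(trimethylsilyl) acetal, C=C(O[Si](C)(C)C)O[Si](C)(C)C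
Why: Mukaiyama-type addition of a silyl ketene acetal to peroxycarbenium ion 20, with axial attack on the half-chair that has the C6 alkenyl and C4 ethyl equatorial and the C6 ethyl axial (the alternative has a 1,3-diaxial ethyl/alkenyl clash), which puts CH2CO2H cis to the C4 ethyl (3R); the silyl ester hydrolyses on work-up.

**Compound list**
1 | methyl (E)-pent-2-enoate | CC/C=C/C(=O)OC | starting material
2 | (E)-but-1-en-1-ylboronic acid | CC/C=C/B(O)O | starting material
3 | methyl (3R,4E)-3-ethylhept-4-enoate | CC/C=C/[C@H](CC)CC(=O)OC | intermediate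
4 | (3R,4E)-3-ethylhept-4-enal | CC/C=C/[C@H](CC)CC=O | intermediate (not isolated)
5 | (4R,5E)-4-ethyloct-5-en-1-yne | CC/C=C/[C@H](CC)CC#C | intermediate
6 | dimethyl[(1E,4R,5E)-4-ethyl-2-methylocta-1,5-dien-1-yl]alane | CC/C=C/[C@H](CC)C/C(C)=C/[Al](C)C | intermediate (not isolated)
7 | (1E,4R,5E)-4-ethyl-1-iodo-2-methylocta-1,5-diene | CC/C=C/[C@H](CC)C/C(C)=C/I | intermediate
8 | 3-ethylcyclobutan-1-one | CCC1CC(=O)C1 | starting material
9 | lithium (3R)-3-ethylcyclobut-1-en-1-olate | [Li+].CC[C@H]1C=C([O-])C1 | intermediate (not isolated)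
10 | (R)-triethyl[(3-ethylcyclobut-1-en-1-yl)oxy]silane | CC[C@H]1C=C(O[Si](CC)(CC)CC)C1 | intermediate
11 | (3R)-3-ethyl-1-[(triethylsilyl)oxy]-5-oxabicyclo[2.1.0]pentane, oxirane oxygen trans to ethyl | CC[C@@H]1C[C@@]2(O[Si](CC)(CC)CC)O[C@@H]12 | intermediate (not isolated)
12 | (2S,3R)-3-ethyl-2-[(triethylsilyl)oxy]cyclobutan-1-one | O=C1C[C@@H](CC)[C@@H]1O[Si](CC)(CC)CC | intermediate
13 | [(1E,4R,5E)-4-ethyl-2-methylocta-1,5-dien-1-yl]lithium | CC/C=C/[C@H](CC)C/C(C)=C/[Li] | intermediate (not isolated)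
14 | (1S,2S,3R)-3-ethyl-1-[(1E,4R,5E)-4-ethyl-2-methylocta-1,5-dien-1-yl]-2-[(triethylsilyl)oxy]cyclobutan-1-ol (major C1 epimer drawn) | CC/C=C/[C@H](CC)C/C(C)=C/[C@@]1(O)C[C@@H](CC)[C@@H]1O[Si](CC)(CC)CC | intermediate
15 | (2R,5E,8R,9E)-2,8-diethyl-1-hydroperoxy-6-methyl-1-[(triethylsilyl)oxy]dodeca-5,9-dien-4-one (C1 epimers) | CC/C=C/[C@H](CC)C/C(C)=C/C(=O)C[C@@H](CC)C(OO)O[Si](CC)(CC)CC | intermediate (not isolated)
16 | (4R)-4-ethyl-6-hydroxy-6-[(1E,4R,5E)-4-ethyl-2-methylocta-1,5-dien-1-yl]-3-[(triethylsilyl)oxy]-1,2-dioxane (anomers at C3 and C6) | CC/C=C/[C@H](CC)C/C(C)=C/C1(O)C[C@@H](CC)C(O[Si](CC)(CC)CC)OO1 | intermediate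
17 | (4R)-4-ethyl-6-[(1E,4R,5E)-4-ethyl-2-methylocta-1,5-dien-1-yl]-3-[(triethylsilyl)oxy]-1,2-dioxan-6-yl acetate (anomers at C3 and C6) | CC/C=C/[C@H](CC)C/C(C)=C/C1(OC(C)=O)C[C@@H](CC)C(O[Si](CC)(CC)CC)OO1 | intermediate
18 | C6 peroxycarbenium triflate: (4R)-4-ethyl-6-alkenyl-3-(triethylsilyloxy)-1,2-dioxan-1-ium with O1=C6 | CC/C=C/[C@H](CC)C/C(C)=C/C1=[O+]OC(O[Si](CC)(CC)CC)[C@H](CC)C1.[O-]S(=O)(=O)C(F)(F)F | intermediate (not isolated)
19 | (4R,6R)-4,6-diethyl-6-[(1E,4R,5E)-4-ethyl-2-methylocta-1,5-dien-1-yl]-3-[(triethylsilyl)oxy]-1,2-dioxane (anomers at C3) | CC/C=C/[C@H](CC)C/C(C)=C/[C@@]1(CC)C[C@@H](CC)C(O[Si](CC)(CC)CC)OO1 | intermediate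
20 | C3 peroxycarbenium triflate: (4R,6R)-4,6-diethyl-6-alkenyl-1,2-dioxan-2-ium with O2=C3 | CC/C=C/[C@H](CC)C/C(C)=C/[C@@]1(CC)C[C@@H](CC)C=[O+]O1.[O-]S(=O)(=O)C(F)(F)F | intermediate (not isolated)
21 | trimethylsilyl 2-[(3R,4R,6R)-4,6-diethyl-6-[(1E,4R,5E)-4-ethyl-2-methylocta-1,5-dien-1-yl]-1,2-dioxan-3-yl]acetate | CC/C=C/[C@H](CC)C/C(C)=C/[C@@]1(CC)C[C@@H](CC)[C@@H](CC(=O)O[Si](C)(C)C)OO1 | intermediate (not isolated)
22 | 2-[(3R,4R,6R)-4,6-diethyl-6-[(1E,4R,5E)-4-ethyl-2-methylocta-1,5-dien-1-yl]-1,2-dioxan-3-yl]acetic acid | CC/C=C/[C@H](CC)C/C(C)=C/[C@@]1(CC)C[C@@H](CC)[C@@H](CC(=O)O)OO1 | target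

**Totals**
Total steps: 10. Longest linear sequence: 8 (steps 1, 2, 3, 6, 7, 8, 9, 10).

**Three steps most likely to fail**

Step 9 (the proposed new ethyl transfer). The risks are attack of Et2Zn on the O–O bond, 1,4-addition or E/Z scrambling in the conjugated cation, and intramolecular capture of the cation by the C3 silyloxy oxygen. The fallback uses only known peroxycarbenium chemistry; it sets out from 17 and comes back at 19. Acetate 17 is treated with TMSOTf and (vinyloxy)trimethylsilane at −78 °C, an established silyl enol ether addition to a peroxycarbenium ion with the same axial approach. This gives 2-[(4R,6S)-4-ethyl-6-[(1E,4R,5E)-4-ethyl-2-methylocta-1,5-dien-1-yl]-3-[(triethylsilyl)oxy]-1,2-dioxan-6-yl]acetaldehyde F6, which has the same spatial arrangement as 19 (the descriptor changes by CIP priority only). NaBH4 in MeOH at 0 °C gives the primary alcohol 2-[(4R,6S)-4-ethyl-6-alkenyl-3-(triethylsilyloxy)-1,2-dioxan-6-yl]ethanol F7. MsCl/Et3N gives its methanesulfonate F8, and NaI in acetone gives the primary iodide (4R,6S)-4-ethyl-6-alkenyl-6-(2-iodoethyl)-3-(triethylsilyloxy)-1,2-dioxane F9. NaBH4 in DMSO at room temperature reduces the C–I bond without touching the peroxide and returns 19.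

Step 7 (ring expansion). The risks are oxidation of the α-silyloxy radical before O2 capture and an unfavourable open/closed equilibrium for the enone-derived hemiketal. The fallback replaces radical O2 insertion by two-electron cleavage and H2O2 addition; it sets out from 14 and comes back at 16. TBAF/AcOH in THF at 0 °C gives (1S,2S,3R)-3-ethyl-1-[(1E,4R,5E)-4-ethyl-2-methylocta-1,5-dien-1-yl]cyclobutane-1,2-diol F1. Glycol cleavage with NaIO4 on silica in CH2Cl2 at 0 °C gives (2R,5E,8R,9E)-2,8-diethyl-6-methyl-4-oxododeca-5,9-dienal F2, kept cold and neutral to protect the α-ethyl centre. Ethereal H2O2 with a trace of PPTS closes the 1,4-dicarbonyl to (4R)-4-ethyl-6-[(1E,4R,5E)-4-ethyl-2-methylocta-1,5-dien-1-yl]-1,2-dioxane-3,6-diol F3. TESCl/imidazole at −20 °C silylates the less hindered secondary hemiacetal hydroxyl and returns 16.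

Step 8 (acetylation). The risk is acylation of the open-chain hydroperoxide 15 instead of the cyclic hemiketal, which would give a perester that decomposes. The fallback changes the leaving-group strategy from acylation to peroxyketalisation; it sets out from 16 and comes back at cation 20. PPTS, MeOH and HC(OMe)3 convert 16, from either its open or closed form, into (4R)-4-ethyl-6-[(1E,4R,5E)-4-ethyl-2-methylocta-1,5-dien-1-yl]-3,6-dimethoxy-1,2-dioxane F4. Et2Zn/TMSOTf at −78 °C ionises only the tertiary alkenyl ketal and gives (4R,6R)-4,6-diethyl-6-[(1E,4R,5E)-4-ethyl-2-methylocta-1,5-dien-1-yl]-3-methoxy-1,2-dioxane F5. TMSOTf with the ketene acetal then ionises F5 to the same cation 20, which continues to 21 and 22.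

**Further compounds**
F1 | step 7 | (1S,2S,3R)-3-ethyl-1-[(1E,4R,5E)-4-ethyl-2-methylocta-1,5-dien-1-yl]cyclobutane-1,2-diol | CC/C=C/[C@H](CC)C/C(C)=C/[C@@]1(O)C[C@@H](CC)[C@@H]1O
F2 | step 7 | (2R,5E,8R,9E)-2,8-diethyl-6-methyl-4-oxododeca-5,9-dienal | CC/C=C/[C@H](CC)C/C(C)=C/C(=O)C[C@@H](CC)C=O
F3 | step 7 | (4R)-4-ethyl-6-[(1E,4R,5E)-4-ethyl-2-methylocta-1,5-dien-1-yl]-1,2-dioxane-3,6-diol | CC/C=C/[C@H](CC)C/C(C)=C/C1(O)C[C@@H](CC)C(O)OO1
F4 | step 8 | (4R)-4-ethyl-6-[(1E,4R,5E)-4-ethyl-2-methylocta-1,5-dien-1-yl]-3,6-dimethoxy-1,2-dioxane | CC/C=C/[C@H](CC)C/C(C)=C/C1(OC)C[C@@H](CC)C(OC)OO1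
F5 | step 8 | (4R,6R)-4,6-diethyl-6-[(1E,4R,5E)-4-ethyl-2-methylocta-1,5-dien-1-yl]-3-methoxy-1,2-dioxane | CC/C=C/[C@H](CC)C/C(C)=C/[C@@]1(CC)C[C@@H](CC)C(OC)OO1
F6 | step 9 | 2-[(4R,6S)-4-ethyl-6-[(1E,4R,5E)-4-ethyl-2-methylocta-1,5-dien-1-yl]-3-[(triethylsilyl)oxy]-1,2-dioxan-6-yl]acetaldehyde | CC/C=C/[C@H](CC)C/C(C)=C/[C@@]1(CC=O)C[C@@H](CC)C(O[Si](CC)(CC)CC)OO1
F7 | step 9 | 2-[(4R,6S)-4-ethyl-6-[(1E,4R,5E)-4-ethyl-2-methylocta-1,5-dien-1-yl]-3-[(triethylsilyl)oxy]-1,2-dioxan-6-yl]ethanol | CC/C=C/[C@H](CC)C/C(C)=C/[C@@]1(CCO)C[C@@H](CC)C(O[Si](CC)(CC)CC)OO1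
F8 | step 9 | 2-[(4R,6S)-4-ethyl-6-[(1E,4R,5E)-4-ethyl-2-methylocta-1,5-dien-1-yl]-3-[(triethylsilyl)oxy]-1,2-dioxan-6-yl]ethyl methanesulfonate | CC/C=C/[C@H](CC)C/C(C)=C/[C@@]1(CCOS(C)(=O)=O)C[C@@H](CC)C(O[Si](CC)(CC)CC)OO1
F9 | step 9 | (4R,6S)-4-ethyl-6-[(1E,4R,5E)-4-ethyl-2-methylocta-1,5-dien-1-yl]-6-(2-iodoethyl)-3-[(triethylsilyl)oxy]-1,2-dioxane | CC/C=C/[C@H](CC)C/C(C)=C/[C@@]1(CCI)C[C@@H](CC)C(O[Si](CC)(CC)CC)OO1
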